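**Retrosynthetic overview**
1. The target is the formal [4+2] homodimer of vinylallenyl ketone 16. The central cyclohexene (ring B) forms last: the conjugated allene C=C of one monomer is the dienophile, and the allene/isopropenyl unit of the other is the diene.
2. Monomer 16 is generated in the flask from alkynyl epoxyquinone 13 by one borohydride operation (unhindered C=O to the cis carbinol; 1,4-hydride to an enolate, then the allenyl ketone).
3. 13 comes from Sonogashira coupling and ketal hydrolysis of bromo epoxy enone 10, which comes from bromide opening and dehydration of the sacrificial oxirane of bis-epoxide 7.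
4. 7 comes from prenylphenol 4 by oxidative dearomatization and double Weitz–Scheffer epoxidation in one flask. Both oxiranes form in that operation: the catalyst sets the unhindered one, which fixes the prenyl-bearing one and is later erased.
5. Ring order: arene (bought) → two oxiranes (step 2) → ring B (step 6).

Assumption: the cinchona-derived ammonium salt is taken to be the pseudoenantiomer that gives mono-epoxide 6 as drawn.

**Step 1**
Reactants: 1 4-methoxyphenol, 2 1-bromo-3-methylbut-2-ene (prenyl bromide)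
Product: 4 4-methoxy-2-(3-methylbut-2-en-1-yl)phenol, via sodium 4-methoxyphenoxide 3 (not isolated)
Conditions: NaH, toluene, 0 °C; then 2, 0 → 23 °C
Reagents that add atoms: none
Why: A sodium phenoxide held as a tight ion pair in a non-polar solvent is alkylated at the ortho carbon by a primary allylic bromide (ortho C-allylation of a phenoxide, SN2), the two ortho positions of 1 are equivalent, and no stereocenter is formed.

**Step 2**
Reactants: 4 4-methoxy-2-(3-methylbut-2-en-1-yl)phenol
Product: 7 (1S,3S,5R,7R)-6,6-dimethoxy-1-(3-methylbut-2-en-1-yl)-4,8-dioxatricyclo[5.1.0.0(3,5)]octan-2-one, via dienone ketal 5 (not isolated), via monoepoxide 6 (not isolated)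
Conditions: PhI(OAc)2, MeOH, 0 °C; evaporate; toluene, N-benzylcinchoninium or N-benzylcinchonidinium chloride (10 mol%, one salt, selected for the drawn configuration), t-BuOOH (1.2 equiv), aq NaOH, 0 °C; then t-BuOOH (3 equiv), 23 °C
Reagents that add atoms: methanol, CO; tert-butyl hydroperoxide, CC(C)(C)OO
Why: Proposed new method: trivalent-iodine oxidative dearomatization in methanol gives quinone monoketal 5; the first Weitz–Scheffer epoxidation, under chiral ammonium phase-transfer control, takes the faster unsubstituted enone alkene and sets its two stereocenters; the slower second epoxidation of the α-prenyl enone occurs on the opposite ring face, both because the peroxide approaches anti to the first oxirane and because the two enone halves are related by the C2 axis through C1 and C4 of the dienone, so the same catalyst handedness selects the opposite face; this sets the prenyl-bearing oxirane (C1 S, C7 R) in the trans-bis-epoxide; the closest known reactions are cinchona phase-transfer epoxidation of quinone monoketals at their unsubstituted alkene and double nucleophilic epoxidation of cyclohexadienone ketals.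

**Step 3**
Reactants: 7 (1S,3S,5R,7R)-6,6-dimethoxy-1-(3-methylbut-2-en-1-yl)-4,8-dioxatricyclo[5.1.0.0(3,5)]octan-2-one
Product: 10 (1S,6R)-3-bromo-5,5-dimethoxy-1-(3-methylbut-2-en-1-yl)-7-oxabicyclo[4.1.0]hept-3-en-2-one, via bromohydrin 8 (not isolated), via mesylate 9 (not isolated)
Conditions: LiBr, AcOH, THF, 0 → 23 °C; then MsCl, Et3N, CH2Cl2, 0 °C
Reagents that add atoms: lithium bromide, [Li+].[Br-]
Why: Bromide opens the oxirane by SN2 at the only secondary carbon α to the ketone (the other α-carbon is quaternary and both β-carbons are neopentyl to the ketal), and mesylation of the trans-bromohydrin triggers E1cB loss of methanesulfonate (epoxy ketone to α-haloenone conversion); the two stereocenters of the sacrificial oxirane are erased and C1 and C6 are untouched.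

**Step 4**
Reactants: 10 (1S,6R)-3-bromo-5,5-dimethoxy-1-(3-methylbut-2-en-1-yl)-7-oxabicyclo[4.1.0]hept-3-en-2-one, 11 2-methylbut-1-en-3-yne
Product: 12 (1S,6R)-5,5-dimethoxy-3-(3-methylbut-3-en-1-yn-1-yl)-1-(3-methylbut-2-en-1-yl)-7-oxabicyclo[4.1.0]hept-3-en-2-one
Conditions: PdCl2(PPh3)2 (5 mol%), CuI (10 mol%), i-Pr2NH, THF, 0 → 23 °C (excess 11, closed flask)
Reagents that add atoms: none
Why: Sonogashira coupling: the α-bromoenone C–Br bond adds readily to zerovalent palladium and the copper acetylide of 11 transmetalates at or below room temperature under a hindered secondary amine, conditions the epoxy ketone and ketal survive; no stereocenter is touched.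

**Step 5**
Reactants: 12 (1S,6R)-5,5-dimethoxy-3-(3-methylbut-3-en-1-yn-1-yl)-1-(3-methylbut-2-en-1-yl)-7-oxabicyclo[4.1.0]hept-3-en-2-one
Product: 13 (1S,6R)-3-(3-methylbut-3-en-1-yn-1-yl)-1-(3-methylbut-2-en-1-yl)-7-oxabicyclo[4.1.0]hept-3-ene-2,5-dione
Conditions: 10% aq oxalic acid on SiO2, CH2Cl2, 23 °C
Reagents that add atoms: water, O
Why: Mild acid-catalysed hydrolysis of the dimethyl ketal through its oxocarbenium ion leaves the oxirane, the enyne and the prenyl group intact; no stereocenter is touched and 13 is used at once.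

**Step 6**
Reactants: 13 (1S,6R)-3-(3-methylbut-3-en-1-yn-1-yl)-1-(3-methylbut-2-en-1-yl)-7-oxabicyclo[4.1.0]hept-3-ene-2,5-dione (two molecules)
Product: 17 target CNP0235815.2, via dilithium enolate alkoxide 14 (not isolated), via propargylic ketone 15 (not isolated), via vinylallenyl ketone 16 (not isolated)
Conditions: LiBH(s-Bu)3 (2.2 equiv), THF, −78 °C; AcOH (2.5 equiv), −78 °C; Et3N (0.2 equiv), −78 → 40 °C, 0.2 M
Reagents that add atoms: none
Why: Proposed new method: the bulky borohydride reduces the unhindered C5 carbonyl from the face opposite the oxirane oxygen (cis epoxy alcohol, C5 S) and adds 1,4 to the α-alkynyl enone at its unsubstituted β-carbon, so the hindered C2 carbonyl stays masked as the alkyne-conjugated enolate 14 until the acid quench; protonation and amine-mediated propargyl–allenyl isomerization give 16, whose electron-poor conjugated allene C=C (dienophile) and allene/isopropenyl diene join through the two central allene carbons and through the ring α-carbon and the diene CH2 terminus; the diene adds to the dienophile face anti to the prenyl group and anti to the isopropenyl group and reacts on its own face that carries the ring C=O, which fixes the spiro center (R) and both exocyclic alkene geometries as in the natural dimer; the closest known reactions are conjugate reduction of enones by trialkylborohydrides, base-mediated alkynyl ketone to allenyl ketone isomerization and thermal [4+2] dimerization of vinylallenes; homochiral pairing also raises the ee of 17 above that of 13.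

**Compound list**
1 | 4-methoxyphenol | COc1ccc(O)cc1 | starting material
2 | 1-bromo-3-methylbut-2-ene (prenyl bromide) | CC(C)=CCBr | starting material
3 | sodium 4-methoxyphenoxide | COc1ccc([O-])cc1.[Na+] | intermediate
4 | 4-methoxy-2-(3-methylbut-2-en-1-yl)phenol | COc1ccc(O)c(CC=C(C)C)c1 | intermediate
5 | 4,4-dimethoxy-2-(3-methylbut-2-en-1-yl)cyclohexa-2,5-dien-1-one | O=C1C=CC(OC)(OC)C=C1CC=C(C)C | intermediate
6 | (1S,6R)-5,5-dimethoxy-3-(3-methylbut-2-en-1-yl)-7-oxabicyclo[4.1.0]hept-3-en-2-one | O=C1[C@H]2O[C@H]2C(OC)(OC)C=C1CC=C(C)C | intermediate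
7 | (1S,3S,5R,7R)-6,6-dimethoxy-1-(3-methylbut-2-en-1-yl)-4,8-dioxatricyclo[5.1.0.0(3,5)]octan-2-one (trans-bis-epoxide) | O=C1[C@H]2O[C@H]2C(OC)(OC)[C@@H]2O[C@]12CC=C(C)C | intermediate
8 | (1S,3R,4S,6R)-3-bromo-4-hydroxy-5,5-dimethoxy-1-(3-methylbut-2-en-1-yl)-7-oxabicyclo[4.1.0]heptan-2-one | O=C1[C@H](Br)[C@@H](O)C(OC)(OC)[C@@H]2O[C@]12CC=C(C)C | intermediate
9 | (1S,3R,4S,6R)-3-bromo-5,5-dimethoxy-1-(3-methylbut-2-en-1-yl)-2-oxo-7-oxabicyclo[4.1.0]heptan-4-yl methanesulfonate | O=C1[C@H](Br)[C@@H](OS(C)(=O)=O)C(OC)(OC)[C@@H]2O[C@]12CC=C(C)C | intermediate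
10 | (1S,6R)-3-bromo-5,5-dimethoxy-1-(3-methylbut-2-en-1-yl)-7-oxabicyclo[4.1.0]hept-3-en-2-one | O=C1C(Br)=CC(OC)(OC)[C@@H]2O[C@]12CC=C(C)C | intermediate
11 | 2-methylbut-1-en-3-yne | C=C(C)C#C | starting material
12 | (1S,6R)-5,5-dimethoxy-3-(3-methylbut-3-en-1-yn-1-yl)-1-(3-methylbut-2-en-1-yl)-7-oxabicyclo[4.1.0]hept-3-en-2-one | O=C1C(C#CC(C)=C)=CC(OC)(OC)[C@@H]2O[C@]12CC=C(C)C | intermediate
13 | (1S,6R)-3-(3-methylbut-3-en-1-yn-1-yl)-1-(3-methylbut-2-en-1-yl)-7-oxabicyclo[4.1.0]hept-3-ene-2,5-dione | O=C1C(C#CC(C)=C)=CC(=O)[C@@H]2O[C@]12CC=C(C)C | intermediate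
14 | dilithium (1S,5S,6S)-3-(3-methylbut-3-en-1-yn-1-yl)-1-(3-methylbut-2-en-1-yl)-7-oxabicyclo[4.1.0]hept-2-ene-2,5-diolate | [Li+].[Li+].[O-]C1=C(C#CC(C)=C)C[C@H]([O-])[C@@H]2O[C@]12CC=C(C)C | intermediate
15 | (1S,5S,6S)-5-hydroxy-3-(3-methylbut-3-en-1-yn-1-yl)-1-(3-methylbut-2-en-1-yl)-7-oxabicyclo[4.1.0]heptan-2-one (both C3 epimers) | O=C1C(C#CC(C)=C)C[C@H](O)[C@@H]2O[C@]12CC=C(C)C | intermediate
16 | (1S,5S,6S)-5-hydroxy-3-(3-methylbuta-1,3-dien-1-ylidene)-1-(3-methylbut-2-en-1-yl)-7-oxabicyclo[4.1.0]heptan-2-one | O=C1C(=C=CC(C)=C)C[C@H](O)[C@@H]2O[C@]12CC=C(C)C | intermediate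
17 | CNP0235815.2: ring B is a cyclohexene (C1 spiro, C2, C3, C4=C5(CH3), C6H2); C1 (R) is also C3 of ring A, a (1S,5S,6S)-5-hydroxy-1-(3-methylbut-2-en-1-yl)-7-oxabicyclo[4.1.0]heptan-2-one; C2 carries an exocyclic 2-methylprop-2-en-1-ylidene with the isopropenyl group cis to C1; C3 is doubly bonded to C3 of ring C, a second (1S,5S,6S)-5-hydroxy-1-(3-methylbut-2-en-1-yl)-7-oxabicyclo[4.1.0]heptan-2-one whose C=O is cis to C2 of ring B | C=C(C)/C=C1/C(=C2/C[C@H](O)[C@@H]3O[C@]3(CC=C(C)C)C2=O)C=C(C)C[C@@]12C[C@H](O)[C@@H]1O[C@]1(CC=C(C)C)C2=O | target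

**Count and risks**
Total steps: 6. Longest linear sequence: 6 (1 → 4 → 7 → 10 → 12 → 13 → 17); 2 and 11 are purchased.

Most likely to fail, step 2 (two oxiranes in one flask; ee of the first epoxidation and the trans relationship of the second). The fallback sets out from prenyl bromide 2 and uses bromine as the blocking group in place of a second oxirane. 2-Bromo-4-methoxyphenol F1 is deprotonated to sodium 2-bromo-4-methoxyphenoxide F2 (NaH, toluene) and C-prenylated with 2 to 2-bromo-4-methoxy-6-(3-methylbut-2-en-1-yl)phenol F3. PhI(OAc)2 in MeOH gives 2-bromo-4,4-dimethoxy-6-(3-methylbut-2-en-1-yl)cyclohexa-2,5-dien-1-one F4. A single Weitz–Scheffer epoxidation (t-BuOOH, aq NaOH, N-benzylcinchoninium or N-benzylcinchonidinium chloride as appropriate for the required configuration of 10), expected to occur only at the prenyl-bearing alkene because the α-bromo enone alkene is deactivated, comes back to the route at 10; compounds 5–9 are not made. If the ee at this hindered alkene is low, 10 is enriched by crystallization, and the homochiral dimerization in step 6 removes most of the minor enantiomer as a separable heterochiral dimer.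

Second, step 6 (two reductions, an isomerization and the dimerization in one flask).

Third, step 3 (opening one of two oxiranes, then dehydration). The fallback sets out from 7 and removes the sacrificial oxirane reductively instead of by substitution. Phenylselenide (from (PhSe)2, NaBH4, AcOH, EtOH) cleaves its Cα–O bond to (1S,4R,6R)-4-hydroxy-5,5-dimethoxy-1-(3-methylbut-2-en-1-yl)-7-oxabicyclo[4.1.0]heptan-2-one F5. MsCl/Et3N takes this through (1S,4R,6R)-5,5-dimethoxy-1-(3-methylbut-2-en-1-yl)-2-oxo-7-oxabicyclo[4.1.0]heptan-4-yl methanesulfonate F6 to (1S,6R)-5,5-dimethoxy-1-(3-methylbut-2-en-1-yl)-7-oxabicyclo[4.1.0]hept-3-en-2-one F7. α-Iodination (I2, pyridine, CH2Cl2) gives (1S,6R)-3-iodo-5,5-dimethoxy-1-(3-methylbut-2-en-1-yl)-7-oxabicyclo[4.1.0]hept-3-en-2-one F8, which undergoes the Sonogashira coupling with 11 under the step 4 conditions and comes back to the route at 12.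

**Further compounds**
F1 | step 2 | 2-bromo-4-methoxyphenol | COc1ccc(O)c(Br)c1
F2 | step 2 | sodium 2-bromo-4-methoxyphenoxide | COc1ccc([O-])c(Br)c1.[Na+]
F3 | step 2 | 2-bromo-4-methoxy-6-(3-methylbut-2-en-1-yl)phenol | COc1cc(Br)c(O)c(CC=C(C)C)c1
F4 | step 2 | 2-bromo-4,4-dimethoxy-6-(3-methylbut-2-en-1-yl)cyclohexa-2,5-dien-1-one | O=C1C(Br)=CC(OC)(OC)C=C1CC=C(C)C
F5 | step 3 | (1S,4R,6R)-4-hydroxy-5,5-dimethoxy-1-(3-methylbut-2-en-1-yl)-7-oxabicyclo[4.1.0]heptan-2-one | O=C1C[C@@H](O)C(OC)(OC)[C@@H]2O[C@]12CC=C(C)C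
F6 | step 3 | (1S,4R,6R)-5,5-dimethoxy-1-(3-methylbut-2-en-1-yl)-2-oxo-7-oxabicyclo[4.1.0]heptan-4-yl methanesulfonate | O=C1C[C@@H](OS(C)(=O)=O)C(OC)(OC)[C@@H]2O[C@]12CC=C(C)C
F7 | step 3 | (1S,6R)-5,5-dimethoxy-1-(3-methylbut-2-en-1-yl)-7-oxabicyclo[4.1.0]hept-3-en-2-one | O=C1C=CC(OC)(OC)[C@@H]2O[C@]12CC=C(C)C
F8 | step 3 | (1S,6R)-3-iodo-5,5-dimethoxy-1-(3-methylbut-2-en-1-yl)-7-oxabicyclo[4.1.0]hept-3-en-2-one | O=C1C(I)=CC(OC)(OC)[C@@H]2O[C@]12CC=C(C)C
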